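(All runs stem from a simulated flask for substances that don't exist; noise was put on by code.)

We have no constants yet, so we read what we need from the two runs, counted as fractions of the D charged. The steps considered are D to Q and X to D over L, Q to J and J to X without it, all reversible, and two L lost to E.

| setting | epsilon | delta | flask |
|---|---|---|---|
| D | 0.50 M | 0.50 M | 0.50 M |
| L | 0.60 mM | 1.2 mM | 0.60 mM |
| remark | the very flask that is asked about, followed so far | run made earlier |  |
| time |  |  | 15 d |

| run | time / d | J / % | Q / % |
|---|---|---|---|
| epsilon | 0.417 | 6.2 | 53.8 |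
| epsilon | 1.04 | 20.3 | 52.4 |
| epsilon | 2.08 | 33.2 | 44.5 |
| epsilon | 3.00 | 42.2 | 36.6 |
| delta | 1.67 | 31.7 | 43.1 |
| delta | 3.00 | 43.7 | 35.7 |
| delta | 5.00 | 51.9 | 30.7 |
| delta | 6.00 | 51.6 | 30.0 |

(scatter of a reading: 1 percentage point)

- share of J in J plus Q at 6.0 min
- share of J in J plus Q at 5.0 h
- share of J in J plus Q at 15 d
- which of J and Q there is more of at 15 d

- the earlier runs were read with a standard deviation of 1 percentage point
- reactions considered so far: D + L <-> Q + L; X + L <-> D + L; Q <-> J; J <-> X; 2 L -> E

We turn L first. By hand, L sits in the D to Q step but not in the Q to J step, so once Q has formed, more L should barely shift the J share in J plus Q. The runs agree: at 3.00 d the epsilon run, with 0.60 mM of L, reads a share of 53.6%, and the delta run, with 1.2 mM, reads 55.0%, a shift of 1.4 percentage points on readings with a scatter of 1 point.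

Next comes D. At fixed L, D reacts pseudo-first-order, so by hand a smaller charge should leave the fractions as they are, though neither run tests this.

Time comes last. The delta share reads 42.4% at 1.67 d, then levels off over 5.00 d and 6.00 d. Pooled, those last two readings give the end share, the J share at which Q and J balance (thermodynamic control), of 63.0%. The gap to it shrinks between the first two delta readings with a half-life of 0.971 d, so 15 d spans 15.4 such half-lives. We therefore commit to 63.0% at 15 d in the flask, with J ahead.

The forecast puts the share at 0.1%, 5.5% and 65%, above our 63.0% at the end, with J leading: “J forms from Q without catalyst”.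

The flask gives 0.136%, 6.40% and 65.5%, which is 2.5 points above our end share, with J at 53.7% and Q at 28.3%.

    D + L ⇌ Q + L, rate k1*[D]*[L] forward; the back reaction follows from the equilibrium constant (K = 2.20, k = 240 L mol⁻¹ h⁻¹)
    X + L ⇌ D + L, rate k2*[L]*[X] forward; the back reaction follows from the equilibrium constant (k = 16.0 L mol⁻¹ h⁻¹)
    Q ⇌ J (K = 1.90, k = 0.0180 h⁻¹)
    J ⇌ X (K = 0.0950, k = 0.0330 h⁻¹)
    2 L → E (k = 12.0 L mol⁻¹ h⁻¹)

In this flask Q and J relax by their own step alone with a half-life of 1.05 d, shorter than the 15 d of the run. We hold the end share of 63.0% against the neighbour flask with 0.0015 M of L, whose J share at 15 d is 65.5%, with J at 53.7%.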